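Assumption (remark on the chemistry): the target SMILES has no stereocentre, stereogenic axis or stereogenic double bond. The compound is achiral, so its constitution alone meets the request for a single enantiomer. The only stereodescriptor in the scheme is the E/Z geometry of the transient push-pull alkenes 6 and F2. It is labile and is erased on aromatisation.

## The problem

The skeleton is a plain indole, a benzene ring (C3a, C4–C7, C7a) fused to a pyrrole ring (N1, C2, C3), and it has no stereocentre. Neither ring closure nor relative configuration is therefore the issue. The issue is position. Bromine stands at C2, C5 and C6, none of which is where an indole takes an electrophile (C3 first, then mixtures), and C5 and C6 are neighbours, so only C5 can be para to the donor N1. The second issue is the gramine unit C3–CH2–NMe2: electrophilic bromine attacks C3 ipso and expels CH2=NMe2+ (retro-Mannich), it oxidises the tertiary amine, and any methylating agent meant for N1 quaternises it. The three C–Br bonds forbid organolithium reagents, dissolving metals, hydrogenolysis and most Pd(0) chemistry late in the route, and a C2–Br on a C3-unsubstituted indole is labile to acid. A synthesis must therefore give each bromine its own control element and bring in the amine last, under non-electrophilic conditions. The feature that allows this is the array N1–C2(Br)=C3–CH2–NMe2 of the pyrrole ring. With one hydride removed from the CH2 it becomes the β-bromovinamidinium ion N1–C2(Br)=C3–CH=N+Me2, which is what a halo-Vilsmeier reaction makes from the lactam unit N1–C2(=O)–C3H2 of an oxindole, and the exocyclic carbon, its nitrogen and both N-methyl groups are the atoms of DMF 4. At the oxindole level the five-membered ring is no longer an enamine, and N1 is an anilide donor that sends Br+ para, to C5, next to a C6 bromine that can be bought.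

## Retrosynthesis

**8 ⇒ 7.** The bond cut is one C–H bond of the exocyclic CH2, removed as hydride, which leaves the indol-3-ylmethyleneiminium bromide 7.
- Against its neighbours: cutting C3–CH2 (Mannich) would ask a thrice-brominated, strongly deactivated indole to act as nucleophile. Cutting CH2–N would need a 3-(halomethyl)indole, a class that ionises and oligomerises.
- Simplification: the atom count does not fall, but the sensitive amine becomes the primary product of a C–C bond-forming reaction and is formed in the last operation.
- Demand on the forward reaction: hydride must go to the exocyclic carbon and not to C2.

**7 ⇒ 6.** The bond cut is C2–Br, replaced by the lactam C2=O of enaminone 6.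
- Against its neighbours: a C2–Br made with Br+ would compete with ipso attack at C3, and one made by C2 metalation would compete with exchange at C5–Br and C6–Br. A C–O to C–Br exchange is position-specific, because the oxygen marks the carbon.
- Simplification: 6 has one bromine fewer and is neutral.
- Demand on the forward reaction: O-activation by a bromophosphorus(V) electrophile, then addition–elimination of bromide at C2, with aromatisation of the pyrrole ring as driving force.

**6 ⇒ 3 + 4 (through 5).** The bond cut is C3=CH.
- For this cut: C3 is the only acidic CH2 of oxindole 3. The electrophile is the bromo-Vilsmeier salt 5, formed from 4 by the same phosphorus reagent that the previous disconnection needs. Both events and the hydride capture therefore fit in one flask (step 3).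
- Simplification: 3 has 13 heavy atoms against 17 in 8, carries no amine and no C2 bromine, and 4 is a bulk solvent.
- Demand on the forward reaction: C-attack of the enol of 3 on 5 without formylation of the benzene ring, which the two bromines deactivate.

**3 ⇒ 2.** The bond cut is N1–CH3.
- For this cut: the methyl group must be in place before step 3, since afterwards any methylating agent would quaternise NMe2.
- Simplification: 2 is the N–H lactam.
- Demand on the forward reaction: N- over C3-methylation of an ambident anion.

**2 ⇒ 1.** The bond cut is C5–Br and not C6–Br.
- For this cut: C5 is para to N1 and can be reached by aromatic substitution. C6 is meta to N1 and cannot, so C6–Br is bought with 6-bromooxindole 1.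
- Demand on the forward reaction: C5 must be chosen over C7 (squeezed between N1 and C6–Br), C4 (meta to N1) and the enolisable C3.

## Roads not taken

**Alternative 1:** (the most obvious) Cut C3–CH2 and C2–Br on a ready-made dibromoindole. In the forward sense, 5,6-dibromo-1-methylindole A1 is aminomethylated (Mannich) to 5,6-dibromo-1-methylgramine A2, and A2 is brominated at C2 with an electrophilic bromine source.
- The 5,6-pattern of A1 cannot be made by direct bromination of an indole. It needs a removable acceptor at C3 (install, dibrominate, hydrolyse, decarboxylate), so the run-up is longer than the whole chosen route.
- The last step puts Br+ on a gramine, where ipso attack at C3 with retro-Mannich loss of the side chain and amine oxidation compete with C2 substitution.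
- The inverse order needs C2 metalation beside two aryl bromides and then a Mannich reaction on a deactivated ring.
- The chosen plan never exposes the amine to Br+ and fixes C2 by an oxygen marker.

**Alternative 2:** (biomimetic) Cut all three C–Br bonds. In the forward sense, 1-methylgramine A3 is brominated exhaustively in strong acid, in imitation of a haloperoxidase, with the protonated side chain as its own protection.
- This is the shortest road on paper, but three positional decisions fall in one flask without a control element.
- C2 is reached only through a 3-bromoindolenine and a 1,2-shift that competes with fragmentation, and C5 and C6 must win over C4 and C7.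
- The isomeric polybromides of a polar amine would be hard to separate.
- In the chosen plan each bromine has its own reason to be where it is: purchase for C6, para-direction by N1 for C5, lactam oxygen for C2.

**Alternative 3:** Cut N1–C2 and C3–C3a (Larock heteroannulation). In the forward sense, 4,5-dibromo-2-iodo-N-methylaniline A4 and N,N-dimethyl-3-(trimethylsilyl)prop-2-yn-1-amine A5 give 5,6-dibromo-1-methyl-2-(trimethylsilyl)gramine A6, which is bromodesilylated at C2.
- The route is convergent and the silyl group steers the regiochemistry.
- Pd(0) must tell C–I from two C–Br bonds at annulation temperature, and A4 itself needs monomethylation and iodination steps.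
- The end is again Br+ on a gramine.
- It is longer and leaves the hardest incompatibility unsolved.

Key step: step 3

## Route

Step 1
Reactants: 1 6-bromooxindole (6-bromo-1,3-dihydro-2H-indol-2-one)
Product: 2 5,6-dibromooxindole (5,6-dibromo-1,3-dihydro-2H-indol-2-one)
Conditions: NBS (1.05 equiv), MeCN, 0 °C to rt, dark
Reagents that add atoms: N-bromosuccinimide, O=C1CCC(=O)N1Br
Why: Electrophilic aromatic bromination of an anilide: N1 directs para to C5, C7 is squeezed between N1 and C6–Br, and C4 is meta to N1; acylation and halogenation of 6-halooxindoles are known to go to C5. In a polar aprotic medium without light, ring substitution should outrun bromination of the C3 enol.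

Step 2
Reactants: 2 5,6-dibromooxindole
Product: 3 5,6-dibromo-1-methyloxindole (5,6-dibromo-1-methyl-1,3-dihydro-2H-indol-2-one)
Conditions: NaH (1.05 equiv), toluene–THF, rt to 60 °C; Me2SO4 (1.05 equiv), 60 °C
Reagents that add atoms: dimethyl sulfate, COS(=O)(=O)OC
Why: N-Alkylation of a lactam sodium salt with a hard electrophile, the protocol known for the parent oxindole; the tight ion pair in a weakly solvating medium should react at N rather than at the softer C3. One equivalent each of base and electrophile limits later enolate methylation, and the aryl bromides are inert.

Step 3
Reactants: 3 5,6-dibromo-1-methyloxindole; 4 N,N-dimethylformamide (DMF)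
Product: 8 2,5,6-tribromo-1-methylgramine, via bromo-Vilsmeier salt 5 (not isolated), via enaminone 6 (not isolated), via iminium bromide 7 (not isolated)
Conditions: (a) POBr3 (2.5 equiv), 4 (3 equiv), ClCH2CH2Cl, 0 °C; then 3, 60 °C; (b) concentrate, THF–EtOH, NaBH4 (excess), −10 to 0 °C; aq. NaOH work-up
Reagents that add atoms: phosphorus oxybromide, O=P(Br)(Br)Br
Why: Proposed new method: 4 and POBr3 give salt 5, which the C3 enol carbon of lactam 3 attacks to give the push-pull enaminone 6 after loss of HBr (first half of a Vilsmeier–Haack–Arnold haloformylation, well known for N-alkyloxindoles). A second POBr3 phosphorylates the now electron-rich lactam oxygen of 6, and bromide replaces the dibromophosphate at C2 by addition–elimination, driven by aromatisation of the pyrrole ring, to give cation 7 (the inverse order of the two events would converge on the same cation). Instead of the usual hydrolysis to the aldehyde, 7 is intercepted by borohydride, so that the formyl carbon, the nitrogen and both methyl groups of 4 remain in the product as C3–CH2–NMe2. The closest known reaction types are the haloformylation of oxindoles to 2-haloindole-3-carbaldehydes and the borohydride reduction of aryl Vilsmeier iminium salts to (dimethylaminomethyl)arenes; what is new is their union on a 2-bromoindol-3-ylmethyleneiminium ion. No ring is closed and no stereocentre is formed. The selectivity needed is hydride attack at the exocyclic CH and not at C2: attack at CH gives an aromatic indole at once, whereas attack at C2 would give a non-aromatic 2-bromoindoline enamine, and the exocyclic carbon is the unhindered terminus of the cation. The C5–Br, C6–Br and product C2–Br bonds are inert to NaBH4, the deactivated benzene ring is not formylated, and the amine appears only in the last operation, so it meets neither Br+ nor a methylating agent.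

## Compound list

1 | 6-bromooxindole (6-bromo-1,3-dihydro-2H-indol-2-one) | O=C1Cc2ccc(Br)cc2N1 | starting material
2 | 5,6-dibromooxindole (5,6-dibromo-1,3-dihydro-2H-indol-2-one) | O=C1Cc2cc(Br)c(Br)cc2N1 | intermediate
3 | 5,6-dibromo-1-methyloxindole (5,6-dibromo-1-methyl-1,3-dihydro-2H-indol-2-one) | CN1C(=O)Cc2cc(Br)c(Br)cc21 | intermediate
4 | N,N-dimethylformamide | CN(C)C=O | starting material
5 | (bromomethylidene)dimethyliminium dibromophosphate (bromo-Vilsmeier salt) | C[N+](C)=CBr.[O-]P(=O)(Br)Br | intermediate
6 | (E)-5,6-dibromo-3-[(dimethylamino)methylidene]-1-methyl-1,3-dihydro-2H-indol-2-one (E/Z-labile, drawn E) | CN(C)/C=C1/C(=O)N(C)c2cc(Br)c(Br)cc21 | intermediate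
7 | N-methyl-N-[(2,5,6-tribromo-1-methyl-1H-indol-3-yl)methylidene]methanaminium bromide | C[N+](C)=Cc1c(Br)n(C)c2cc(Br)c(Br)cc12.[Br-] | intermediate
8 | 2,5,6-tribromo-1-methylgramine (achiral) | CN(C)Cc1c(Br)n(C)c2cc(Br)c(Br)cc12 | target

## Step count and risks

Total step count: 3. Longest linear sequence: 3 (1 → 2 → 3 → 8); 4 enters in step 3.

**Step 3 (key step, bears the label "Proposed new method:").**
- What may go wrong:
  - The acidic phosphorus bromide residues destroy the borohydride, so the cation survives to the aqueous work-up and is hydrolysed.
  - Hydride is delivered to C2 in a conjugate sense, with loss of bromide.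
  - Liberated borane complexes the new tertiary amine where the alcohol co-solvent does not solvolyse it fast enough.
- Fallback (known chemistry): it sets out from 3. The haloformylation is run as in part (a) but finished by the usual aqueous sodium acetate hydrolysis of 7, which gives the neutral, crystallisable 2,5,6-tribromo-1-methylindole-3-carbaldehyde F1, free of phosphorus acids. F1 is then submitted to a separate reductive amination with dimethylamine and NaBH(OAc)3 in 1,2-dichloroethane at room temperature. This hydride is too mild for conjugate attack, and the temperature is too low for displacement of C2–Br by the amine. The fallback comes back to the route at 8.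

**Step 2.**
- What may go wrong: the ambident anion is methylated at C3. Proton transfer from product to unreacted salt then leads to further C-methylation, because the two ring bromines make C3–H more acidic.
- Fallback: it sets out from 2 and blocks C3 before nitrogen is touched. Condensation of 2 with DMF dimethyl acetal in warm toluene gives (E)-5,6-dibromo-3-[(dimethylamino)methylidene]-1,3-dihydro-2H-indol-2-one F2, which has no C3–H and a non-nucleophilic vinylogous-urea nitrogen. MeI and K2CO3 in DMF then methylate N1 only. The fallback comes back to the route at 6, now isolated, which is taken on with POBr3 alone to 7 and with NaBH4 to 8 as in step 3.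

**Step 1.**
- What may go wrong: bromination through the C3 enol competes with a ring substitution that C6–Br has slowed, and some attack occurs at C7.
- Fallback: it sets out from 1 and accepts C3 bromination instead of fighting it. About three equivalents of NBS in aqueous tert-butanol give 3,3,5,6-tetrabromo-1,3-dihydro-2H-indol-2-one F3. Zinc dust in acetic acid at room temperature then removes only the two α-carbonyl bromines at C3 and leaves the aryl bromides. The fallback comes back to the route at 2.

## Further compounds

F1 | step 3 | 2,5,6-tribromo-1-methyl-1H-indole-3-carbaldehyde | O=Cc1c(Br)n(C)c2cc(Br)c(Br)cc12
F2 | step 2 | (E)-5,6-dibromo-3-[(dimethylamino)methylidene]-1,3-dihydro-2H-indol-2-one (E/Z-labile, drawn E) | CN(C)/C=C1/C(=O)Nc2cc(Br)c(Br)cc21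
F3 | step 1 | 3,3,5,6-tetrabromo-1,3-dihydro-2H-indol-2-one | O=C1Nc2cc(Br)c(Br)cc2C1(Br)Br
A1 | alternative 1 | 5,6-dibromo-1-methyl-1H-indole | Cn1ccc2cc(Br)c(Br)cc21
A2 | alternative 1 | 5,6-dibromo-1-methylgramine | CN(C)Cc1cn(C)c2cc(Br)c(Br)cc12
A3 | alternative 2 | 1-methylgramine | CN(C)Cc1cn(C)c2ccccc12
A4 | alternative 3 | 4,5-dibromo-2-iodo-N-methylaniline | CNc1cc(Br)c(Br)cc1I
A5 | alternative 3 | N,N-dimethyl-3-(trimethylsilyl)prop-2-yn-1-amine | CN(C)CC#C[Si](C)(C)C
A6 | alternative 3 | 5,6-dibromo-1-methyl-2-(trimethylsilyl)gramine | CN(C)Cc1c([Si](C)(C)C)n(C)c2cc(Br)c(Br)cc12
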